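**Retrosynthetic overview**
1. Target ← global desilylation ← Pd-catalysed Suzuki–Miyaura union (chain C11–C12) of a ring-bearing (Z)-alkenyl MIDA boronate with an all-E pentaenyl iodide.
2. Ring-bearing boronate ← key step: ligand-controlled nickel-catalysed coupling of a bicyclic lactol tert-butyl carbonate with a cis-1,2-diborylpropene (Bpin reacts, B(MIDA) is kept); it forms the ring C2–chain C13 bond and sets C2.
3. Bicyclic carbonate: cyclohexane ring first (mesityl oxide/methyl acetoacetate annulation), dihydrofuran ring second (acid rearrangement of an epoxy enol ether); C7a by Sharpless epoxidation, C6 by substrate-controlled ketone reduction.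
4. Pentaenyl iodide ← Horner–Wadsworth–Emmons union of an iododienal and a dienyl phosphonate (both from small enynols); diborylpropene ← propyne bromoboration, then Miyaura borylation.

Assumption: both enynols are bought as pure E isomers, the lactol-carbon (C2) anomers are carried as mixtures up to the nickel step, and locants are those of the benzofuran ring (C2, C6, C7a) and the tetradecahexaenol chain (C1–C14) of the target.

**Fragment A (ring electrophile)**

Step 1
Reactants: 1 mesityl oxide (4-methylpent-3-en-2-one); 2 methyl acetoacetate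
Product: 3 methyl 2,6,6-trimethyl-4-oxocyclohex-2-ene-1-carboxylate (racemic)
Conditions: ZnCl2 (0.3 equiv), heptane–toluene, reflux, Dean–Stark
Reagents that add atoms: none
Why: Lewis-acid-promoted Michael addition of the acetoacetate to the enone followed by intramolecular aldol condensation (Robinson-type annulation) builds the six-membered ring with the gem-dimethyl group, the ring methyl and the future furan carbon (the ester) in place; the single stereocentre is erased in step 2.

Step 2
Reactants: 3 methyl 2,6,6-trimethyl-4-oxocyclohex-2-ene-1-carboxylate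
Product: 4 methyl 7,9,9-trimethyl-1,4-dioxaspiro[4.5]dec-7-ene-8-carboxylate
Conditions: HOCH2CH2OH (3 equiv), p-TsOH (cat.), toluene, reflux, Dean–Stark
Reagents that add atoms: ethylene glycol, OCCO
Why: Acid-catalysed ketalisation of the enone runs through the dienol, so the double bond moves into the tetrasubstituted position conjugated with the ester (ketalisation with double-bond transposition) and the intermediate becomes achiral.

Step 3
Reactants: 4 methyl 7,9,9-trimethyl-1,4-dioxaspiro[4.5]dec-7-ene-8-carboxylate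
Product: 5 (7,9,9-trimethyl-1,4-dioxaspiro[4.5]dec-7-en-8-yl)methanol
Conditions: LiAlH4, Et2O, 0 °C
Reagents that add atoms: none
Why: Hydride reduction of the hindered conjugated ester to the primary allylic alcohol leaves the ketal and the tetrasubstituted alkene untouched (ester reduction).

Step 4
Reactants: 5 (7,9,9-trimethyl-1,4-dioxaspiro[4.5]dec-7-en-8-yl)methanol
Product: 6 [(1R,6R)-4,4-(ethylenedioxy)-2,2,6-trimethyl-7-oxabicyclo[4.1.0]heptan-1-yl]methanol
Conditions: Ti(OiPr)4 (0.2 equiv), D-(−)-diethyl tartrate (0.25 equiv), t-BuOOH, 4 Å molecular sieves, CH2Cl2, −20 °C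
Reagents that add atoms: tert-butyl hydroperoxide, CC(C)(C)OO
Why: Sharpless asymmetric epoxidation of the achiral allylic alcohol is pure reagent control, and the D-(−)-tartrate catalyst delivers oxygen to the face that makes the methyl-bearing epoxide carbon (the future C7a) R.

Step 5
Reactants: 6 [(1R,6R)-4,4-(ethylenedioxy)-2,2,6-trimethyl-7-oxabicyclo[4.1.0]heptan-1-yl]methanol
Product: 7 (1S,6R)-4,4-(ethylenedioxy)-2,2,6-trimethyl-7-oxabicyclo[4.1.0]heptane-1-carbaldehyde
Conditions: Dess–Martin periodinane, pyridine, CH2Cl2, 0 °C to rt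
Reagents that add atoms: none
Why: Buffered Dess–Martin oxidation gives the epoxy aldehyde, which has no α-hydrogen and so cannot epimerise (alcohol oxidation).

Step 6
Reactants: 8 chloromethyl methyl ether
Product: 9 (methoxymethyl)triphenylphosphonium chloride
Conditions: PPh3, toluene, 50 °C
Reagents that add atoms: triphenylphosphine, c1ccc(cc1)P(c1ccccc1)c1ccccc1
Why: Quaternisation of triphenylphosphine by the reactive α-chloro ether gives the Wittig salt that will supply the lactol carbon (phosphonium salt formation).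

Step 7
Reactants: 7 (1S,6R)-4,4-(ethylenedioxy)-2,2,6-trimethyl-7-oxabicyclo[4.1.0]heptane-1-carbaldehyde; 9 (methoxymethyl)triphenylphosphonium chloride
Product: 13 (7aR)-2-hydroxy-4,4,7a-trimethyl-2,4,5,7a-tetrahydro-1-benzofuran-6(7H)-one (keto lactol; both C2 anomers), via phosphorus ylide 10 (not isolated), via epoxy enol ether 11 (not isolated), via methoxy acetal 12 (not isolated)
Conditions: 9, KN(SiMe3)2, THF, 0 °C; 7, −78 to 0 °C; then 1 M aq. HCl, THF, 0 °C to rt
Reagents that add atoms: water, O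
Why: Wittig methoxymethylenation gives the epoxy enol ether, acid then opens the epoxide at the carbon next to the enol ether and the retained tertiary oxygen closes the dihydrofuran on the oxocarbenium carbon (furanoid oxide rearrangement), and the same aqueous acid hydrolyses the methyl acetal and the dioxolane; the C7a–O bond is never broken, so C7a stays R.

Step 8
Reactants: 13 (7aR)-2-hydroxy-4,4,7a-trimethyl-2,4,5,7a-tetrahydro-1-benzofuran-6(7H)-one
Product: 14 tert-butyl [(7aR)-4,4,7a-trimethyl-6-oxo-2,4,5,6,7,7a-hexahydro-1-benzofuran-2-yl] carbonate (both C2 anomers)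
Conditions: Boc2O, DMAP (cat.), CH2Cl2, −20 to 0 °C
Reagents that add atoms: di-tert-butyl dicarbonate, CC(C)(C)OC(=O)OC(=O)OC(C)(C)C
Why: DMAP-catalysed acylation of the lactol hydroxyl gives an allylic acetal carbonate that is hydride-stable and a good leaving group for the later allyl-metal chemistry (O-acylation).

Step 9
Reactants: 14 tert-butyl [(7aR)-4,4,7a-trimethyl-6-oxo-2,4,5,6,7,7a-hexahydro-1-benzofuran-2-yl] carbonate
Product: 15 tert-butyl [(6S,7aR)-6-hydroxy-4,4,7a-trimethyl-2,4,5,6,7,7a-hexahydro-1-benzofuran-2-yl] carbonate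
Conditions: Li[(s-Bu)3BH], THF, −78 °C; then H2O
Reagents that add atoms: none
Why: Substrate-controlled bulky-hydride reduction: the axial methyl groups on C4 and C7a block the axial approach, so hydride adds equatorially and gives the axial (6S) alcohol cis to the angular methyl (the loliolide relationship), while the carbonate survives at −78 °C.

Step 10
Reactants: 15 tert-butyl [(6S,7aR)-6-hydroxy-4,4,7a-trimethyl-2,4,5,6,7,7a-hexahydro-1-benzofuran-2-yl] carbonate
Product: 16 tert-butyl [(6S,7aR)-6-[(tert-butyldimethylsilyl)oxy]-4,4,7a-trimethyl-2,4,5,6,7,7a-hexahydro-1-benzofuran-2-yl] carbonate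
Conditions: TBSCl, imidazole, DMF, 35 °C
Reagents that add atoms: tert-butyldimethylsilyl chloride, CC(C)(C)[Si](C)(C)Cl
Why: Base-mediated silylation protects the secondary alcohol without a Lewis acid that could ionise the acetal carbonate (silyl ether formation).

**Fragment B (cis-diborylpropene)**

Step 11
Reactants: 17 propyne
Product: 19 2-[(1Z)-2-bromoprop-1-en-1-yl]-6-methyl-1,3,6,2-dioxazaborocane-4,8-dione, via bromoalkenyl dibromoborane 18 (not isolated)
Conditions: BBr3, CH2Cl2, −78 °C; then disodium N-methyliminodiacetate, MeCN, −40 to 0 °C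
Reagents that add atoms: boron tribromide, BrB(Br)Br; disodium N-methyliminodiacetate, CN(CC(=O)[O-])CC(=O)[O-].[Na+].[Na+]
Why: syn-Bromoboration of propyne puts boron on the terminal carbon cis to bromine, and complexation with MIDA at low temperature locks that Z geometry before it can isomerise (haloboration, then boronate formation).

Step 12
Reactants: 19 2-[(1Z)-2-bromoprop-1-en-1-yl]-6-methyl-1,3,6,2-dioxazaborocane-4,8-dione
Product: 20 6-methyl-2-[(1E)-2-(4,4,5,5-tetramethyl-1,3,2-dioxaborolan-2-yl)prop-1-en-1-yl]-1,3,6,2-dioxazaborocane-4,8-dione (the two boron groups cis)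
Conditions: B2pin2, PdCl2(MeCN)2 (3 mol %), SPhos (6 mol %), KOAc, toluene, 45 °C
Reagents that add atoms: bis(pinacolato)diboron, CC1(C)OB(OC1(C)C)B1OC(C)(C)C(C)(C)O1
Why: Miyaura borylation replaces the alkenyl bromide with retention of geometry, and the sp3-hybridised MIDA boronate is inert under these anhydrous acetate conditions.

**Fragment C (pentaenyl iodide)**

Step 13
Reactants: 21 (E)-pent-2-en-4-yn-1-ol
Product: 22 tert-butyldimethyl{[(2E)-pent-2-en-4-yn-1-yl]oxy}silane
Conditions: TBSCl, imidazole, CH2Cl2, 0 °C to rt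
Reagents that add atoms: tert-butyldimethylsilyl chloride, CC(C)(C)[Si](C)(C)Cl
Why: Silylation removes the acidic hydroxyl before the organoaluminium step (silyl ether formation).

Step 14
Reactants: 22 tert-butyldimethyl{[(2E)-pent-2-en-4-yn-1-yl]oxy}silane
Product: 25 (2E,4E)-6-[(tert-butyldimethylsilyl)oxy]-3-methylhexa-2,4-dien-1-ol, via alkenylalane 23 (not isolated), via lithium alanate 24 (not isolated)
Conditions: AlMe3 (2 equiv), Cp2ZrCl2 (0.25 equiv), CH2Cl2, 0 °C to rt; volatiles removed; n-BuLi, THF, −78 °C; (CH2O)n, rt; then H2O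
Reagents that add atoms: trimethylaluminium, C[Al](C)C; formaldehyde (as paraformaldehyde), C=O
Why: Zirconium-catalysed methylalumination (Negishi carboalumination) adds methyl and aluminium syn with methyl on the internal carbon, and the alanate is hydroxymethylated with retention, which fixes the E trisubstituted alkene.

Step 15
Reactants: 25 (2E,4E)-6-[(tert-butyldimethylsilyl)oxy]-3-methylhexa-2,4-dien-1-ol
Product: 26 {[(2E,4E)-6-bromo-4-methylhexa-2,4-dien-1-yl]oxy}(tert-butyl)dimethylsilane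
Conditions: CBr4, PPh3, CH2Cl2, −20 °C
Reagents that add atoms: carbon tetrabromide, BrC(Br)(Br)Br
Why: Appel bromination converts the primary allylic alcohol into the bromide under neutral conditions that keep the silyl ether and the diene geometry.

Step 16
Reactants: 26 {[(2E,4E)-6-bromo-4-methylhexa-2,4-dien-1-yl]oxy}(tert-butyl)dimethylsilane
Product: 27 diethyl [(2E,4E)-6-[(tert-butyldimethylsilyl)oxy]-3-methylhexa-2,4-dien-1-yl]phosphonate
Conditions: P(OEt)3, neat, 90 °C
Reagents that add atoms: triethyl phosphite, CCOP(OCC)OCC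
Why: Michaelis–Arbuzov reaction at the unhindered primary allylic carbon gives the phosphonate for the olefination.

Step 17
Reactants: 28 (E)-3-methylpent-2-en-4-yn-1-ol
Product: 29 (2E,4E)-3-methyl-5-(tributylstannyl)penta-2,4-dien-1-ol
Conditions: Bu3SnH, PdCl2(PPh3)2 (2 mol %), THF, 0 °C
Reagents that add atoms: tributyltin hydride, CCCC[SnH](CCCC)CCCC
Why: Palladium-catalysed syn hydrostannation of the terminal alkyne of the E-enynol puts tin on the terminal carbon and gives the (E)-alkenylstannane; the minor internal regioisomer is removed by chromatography.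

Step 18
Reactants: 29 (2E,4E)-3-methyl-5-(tributylstannyl)penta-2,4-dien-1-ol
Product: 30 (2E,4E)-5-iodo-3-methylpenta-2,4-dien-1-ol
Conditions: I2, CH2Cl2, 0 °C, dark
Reagents that add atoms: iodine, II
Why: Iododestannylation replaces tin by iodine with retention of alkene geometry.

Step 19
Reactants: 30 (2E,4E)-5-iodo-3-methylpenta-2,4-dien-1-ol
Product: 31 (2E,4E)-5-iodo-3-methylpenta-2,4-dienal
Conditions: MnO2, CH2Cl2, rt, dark
Reagents that add atoms: none
Why: Manganese dioxide oxidises the allylic alcohol to the dienal without touching the alkenyl iodide or the alkene geometry (allylic oxidation).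

Step 20
Reactants: 27 diethyl [(2E,4E)-6-[(tert-butyldimethylsilyl)oxy]-3-methylhexa-2,4-dien-1-yl]phosphonate; 31 (2E,4E)-5-iodo-3-methylpenta-2,4-dienal
Product: 33 tert-butyl{[(2E,4E,6E,8E,10E)-11-iodo-4,9-dimethylundeca-2,4,6,8,10-pentaen-1-yl]oxy}dimethylsilane, via phosphonate carbanion 32 (not isolated)
Conditions: 27, NaN(SiMe3)2, THF, −78 °C; 31, −78 to 0 °C, dark
Reagents that add atoms: none
Why: Horner–Wadsworth–Emmons olefination of the allylic phosphonate anion with the dienal forms the central disubstituted double bond with high E selectivity, and the alkenyl iodide is inert to these conditions.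

**Fragment union and end game**

Step 21
Reactants: 16 tert-butyl [(6S,7aR)-6-[(tert-butyldimethylsilyl)oxy]-4,4,7a-trimethyl-2,4,5,6,7,7a-hexahydro-1-benzofuran-2-yl] carbonate; 20 cis-diborylpropene (Bpin/B(MIDA))
Product: 34 2-[(1Z)-2-[(2S,6S,7aR)-6-[(tert-butyldimethylsilyl)oxy]-4,4,7a-trimethyl-2,4,5,6,7,7a-hexahydro-1-benzofuran-2-yl]prop-1-en-1-yl]-6-methyl-1,3,6,2-dioxazaborocane-4,8-dione
Conditions: Ni(cod)2 (10 mol %), TADDOL-derived phenylphosphonite (20 mol %, enantiomer fixed by screening), 20 (1.5 equiv), THF, 30 °C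
Reagents that add atoms: none
Why: Proposed new method: a chiral zerovalent nickel–phosphonite complex ionises either anomer of the allylic acetal carbonate (loss of CO2) to an oxygen-substituted allyl divalent nickel tert-butoxide whose two faces equilibrate through the free oxocarbenium ion, the nickel-bound tert-butoxide activates the pinacol boronate for base-free transmetalation while the MIDA boron stays inert, and inner-sphere reductive elimination at the unhindered acetal carbon (the other allyl terminus is fully substituted) forms the C2–alkenyl bond with retention of alkene geometry on the face chosen by the ligand, which sets (2S) from the anomeric mixture; the closest known reactions are the nickel-catalysed enantioselective arylation of 2H-chromene acetals with arylboron reagents and base-free allylic Suzuki–Miyaura couplings of allyl carbonates, neither shown for a non-aromatic bicyclic 2-acyloxy-2,5-dihydrofuran, for a hindered alkenyl boronate or under catalyst-controlled diastereoselection.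

Step 22
Reactants: 34 ring-bearing (Z)-alkenyl MIDA boronate; 33 pentaenyl iodide
Product: 36 tert-butyl{[(2E,4E,6E,8E,10E,12Z)-13-[(2S,6S,7aR)-6-[(tert-butyldimethylsilyl)oxy]-4,4,7a-trimethyl-2,4,5,6,7,7a-hexahydro-1-benzofuran-2-yl]-4,9-dimethyltetradeca-2,4,6,8,10,12-hexaen-1-yl]oxy}dimethylsilane, via alkenylboronic acid 35 (not isolated)
Conditions: Pd(OAc)2 (5 mol %), SPhos (10 mol %), 3 M aq. K3PO4, THF, 40 °C, degassed, dark
Reagents that add atoms: none
Why: Slow-release Suzuki–Miyaura coupling: aqueous phosphate unmasks the MIDA boronate gradually so the sensitive alkenylboronic acid couples with the pentaenyl iodide as it forms, with retention at both alkenes, giving the 12Z,10E diene junction.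

Step 23
Reactants: 36 bis-silyl ether
Product: 37 (2E,4E,6E,8E,10E,12Z)-13-[(2S,6S,7aR)-6-hydroxy-4,4,7a-trimethyl-2,4,5,6,7,7a-hexahydro-1-benzofuran-2-yl]-4,9-dimethyltetradeca-2,4,6,8,10,12-hexaen-1-ol (target)
Conditions: Bu4NF, THF, 0 °C to rt, dark
Reagents that add atoms: none
Why: Fluoride cleaves both silyl ethers under non-acidic conditions, so the acid-labile C2 centre and the polyene geometry are untouched (desilylation).

**Compound list**
1 | mesityl oxide | CC(=O)C=C(C)C | starting material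
2 | methyl acetoacetate | COC(=O)CC(C)=O | starting material
3 | methyl 2,6,6-trimethyl-4-oxocyclohex-2-ene-1-carboxylate (racemic) | COC(=O)C1C(C)=CC(=O)CC1(C)C | intermediate
4 | methyl 7,9,9-trimethyl-1,4-dioxaspiro[4.5]dec-7-ene-8-carboxylate | COC(=O)C1=C(C)CC2(CC1(C)C)OCCO2 | intermediate
5 | (7,9,9-trimethyl-1,4-dioxaspiro[4.5]dec-7-en-8-yl)methanol | OCC1=C(C)CC2(CC1(C)C)OCCO2 | intermediate
6 | [(1R,6R)-4,4-(ethylenedioxy)-2,2,6-trimethyl-7-oxabicyclo[4.1.0]heptan-1-yl]methanol | OC[C@@]12O[C@]1(C)CC3(CC2(C)C)OCCO3 | intermediate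
7 | (1S,6R)-4,4-(ethylenedioxy)-2,2,6-trimethyl-7-oxabicyclo[4.1.0]heptane-1-carbaldehyde | O=C[C@@]12O[C@]1(C)CC3(CC2(C)C)OCCO3 | intermediate
8 | chloromethyl methyl ether | COCCl | starting material
9 | (methoxymethyl)triphenylphosphonium chloride | COC[P+](c1ccccc1)(c1ccccc1)c1ccccc1.[Cl-] | intermediate
10 | (methoxymethylidene)triphenylphosphorane (phosphorus ylide) | COC=P(c1ccccc1)(c1ccccc1)c1ccccc1 | intermediate
11 | (1S,6R)-4,4-(ethylenedioxy)-1-(2-methoxyethenyl)-2,2,6-trimethyl-7-oxabicyclo[4.1.0]heptane (epoxy enol ether, E/Z mixture) | COC=C[C@@]12O[C@]1(C)CC3(CC2(C)C)OCCO3 | intermediate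
12 | (7aR)-6,6-(ethylenedioxy)-2-methoxy-4,4,7a-trimethyl-2,4,5,6,7,7a-hexahydro-1-benzofuran (methoxy acetal, C2 anomers) | COC1C=C2C(C)(C)CC3(C[C@@]2(C)O1)OCCO3 | intermediate
13 | (7aR)-2-hydroxy-4,4,7a-trimethyl-2,4,5,7a-tetrahydro-1-benzofuran-6(7H)-one (C2 anomers) | OC1C=C2C(C)(C)CC(=O)C[C@@]2(C)O1 | intermediate
14 | tert-butyl [(7aR)-4,4,7a-trimethyl-6-oxo-2,4,5,6,7,7a-hexahydro-1-benzofuran-2-yl] carbonate (C2 anomers) | CC(C)(C)OC(=O)OC1C=C2C(C)(C)CC(=O)C[C@@]2(C)O1 | intermediate
15 | tert-butyl [(6S,7aR)-6-hydroxy-4,4,7a-trimethyl-2,4,5,6,7,7a-hexahydro-1-benzofuran-2-yl] carbonate (C2 anomers) | CC(C)(C)OC(=O)OC1C=C2C(C)(C)C[C@H](O)C[C@@]2(C)O1 | intermediate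
16 | tert-butyl [(6S,7aR)-6-[(tert-butyldimethylsilyl)oxy]-4,4,7a-trimethyl-2,4,5,6,7,7a-hexahydro-1-benzofuran-2-yl] carbonate (C2 anomers) | CC(C)(C)OC(=O)OC1C=C2C(C)(C)C[C@H](O[Si](C)(C)C(C)(C)C)C[C@@]2(C)O1 | intermediate
17 | propyne | CC#C | starting material
18 | dibromo[(1Z)-2-bromoprop-1-en-1-yl]borane | C/C(Br)=C/B(Br)Br | intermediate
19 | 2-[(1Z)-2-bromoprop-1-en-1-yl]-6-methyl-1,3,6,2-dioxazaborocane-4,8-dione | C/C(Br)=C/B1OC(=O)CN(C)CC(=O)O1 | intermediate
20 | 6-methyl-2-[(1E)-2-(4,4,5,5-tetramethyl-1,3,2-dioxaborolan-2-yl)prop-1-en-1-yl]-1,3,6,2-dioxazaborocane-4,8-dione (boron groups cis) | C/C(B1OC(C)(C)C(C)(C)O1)=C/B2OC(=O)CN(C)CC(=O)O2 | intermediate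
21 | (E)-pent-2-en-4-yn-1-ol | OC/C=C/C#C | starting material
22 | tert-butyldimethyl{[(2E)-pent-2-en-4-yn-1-yl]oxy}silane | C#C/C=C/CO[Si](C)(C)C(C)(C)C | intermediate
23 | [(1E,3E)-5-[(tert-butyldimethylsilyl)oxy]-2-methylpenta-1,3-dien-1-yl]dimethylalane | C[Al](C)/C=C(C)/C=C/CO[Si](C)(C)C(C)(C)C | intermediate
24 | lithium butyl[(1E,3E)-5-[(tert-butyldimethylsilyl)oxy]-2-methylpenta-1,3-dien-1-yl]dimethylalanate | [Li+].CCCC[Al-](C)(C)/C=C(C)/C=C/CO[Si](C)(C)C(C)(C)C | intermediate
25 | (2E,4E)-6-[(tert-butyldimethylsilyl)oxy]-3-methylhexa-2,4-dien-1-ol | OC/C=C(C)/C=C/CO[Si](C)(C)C(C)(C)C | intermediate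
26 | {[(2E,4E)-6-bromo-4-methylhexa-2,4-dien-1-yl]oxy}(tert-butyl)dimethylsilane | BrC/C=C(C)/C=C/CO[Si](C)(C)C(C)(C)C | intermediate
27 | diethyl [(2E,4E)-6-[(tert-butyldimethylsilyl)oxy]-3-methylhexa-2,4-dien-1-yl]phosphonate | CCOP(=O)(OCC)C/C=C(C)/C=C/CO[Si](C)(C)C(C)(C)C | intermediate
28 | (E)-3-methylpent-2-en-4-yn-1-ol | C#C/C(C)=C/CO | starting material
29 | (2E,4E)-3-methyl-5-(tributylstannyl)penta-2,4-dien-1-ol | CCCC[Sn](CCCC)(CCCC)/C=C/C(C)=C/CO | intermediate
30 | (2E,4E)-5-iodo-3-methylpenta-2,4-dien-1-ol | I/C=C/C(C)=C/CO | intermediate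
31 | (2E,4E)-5-iodo-3-methylpenta-2,4-dienal | I/C=C/C(C)=C/C=O | intermediate
32 | sodium salt of the carbanion of 27 (phosphonate carbanion) | [Na+].CCOP(=O)(OCC)[CH-]/C=C(C)/C=C/CO[Si](C)(C)C(C)(C)C | intermediate
33 | tert-butyl{[(2E,4E,6E,8E,10E)-11-iodo-4,9-dimethylundeca-2,4,6,8,10-pentaen-1-yl]oxy}dimethylsilane | I/C=C/C(C)=C/C=C/C=C(C)/C=C/CO[Si](C)(C)C(C)(C)C | intermediate
34 | 2-[(1Z)-2-[(2S,6S,7aR)-6-[(tert-butyldimethylsilyl)oxy]-4,4,7a-trimethyl-2,4,5,6,7,7a-hexahydro-1-benzofuran-2-yl]prop-1-en-1-yl]-6-methyl-1,3,6,2-dioxazaborocane-4,8-dione | C/C(=C/B3OC(=O)CN(C)CC(=O)O3)[C@@H]1C=C2C(C)(C)C[C@H](O[Si](C)(C)C(C)(C)C)C[C@@]2(C)O1 | intermediate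
35 | [(1Z)-2-[(2S,6S,7aR)-6-[(tert-butyldimethylsilyl)oxy]-4,4,7a-trimethyl-2,4,5,6,7,7a-hexahydro-1-benzofuran-2-yl]prop-1-en-1-yl]boronic acid | C/C(=C/B(O)O)[C@@H]1C=C2C(C)(C)C[C@H](O[Si](C)(C)C(C)(C)C)C[C@@]2(C)O1 | intermediate
36 | bis(tert-butyldimethylsilyl) ether of the target (both hydroxyls silylated) | C/C(=C/C=C/C(C)=C/C=C/C=C(C)/C=C/CO[Si](C)(C)C(C)(C)C)[C@@H]1C=C2C(C)(C)C[C@H](O[Si](C)(C)C(C)(C)C)C[C@@]2(C)O1 | intermediate
37 | (2E,4E,6E,8E,10E,12Z)-13-[(2S,6S,7aR)-6-hydroxy-4,4,7a-trimethyl-2,4,5,6,7,7a-hexahydro-1-benzofuran-2-yl]-4,9-dimethyltetradeca-2,4,6,8,10,12-hexaen-1-ol | C/C(=C/C=C/C(C)=C/C=C/C=C(C)/C=C/CO)[C@@H]1C=C2C(C)(C)C[C@H](O)C[C@@]2(C)O1 | target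

**Step count and risks**
Total steps: 23. Longest linear sequence: 12 (steps 1, 2, 3, 4, 5, 7, 8, 9, 10, 21, 22, 23).

Step 21 (the new nickel coupling; facial control at C2 and transmetalation of a hindered boronate are untested). Fallback with known chemistry, from 16 and 20 back to 34: 20 is treated briefly with aqueous KHF2 in MeOH at 0 °C, which converts only the pinacol ester and gives potassium trifluoro[(1E)-1-(6-methyl-4,8-dioxo-1,3,6,2-dioxazaborocan-2-yl)prop-1-en-2-yl]borate F1. BF3·OEt2 in MeCN at −40 °C then ionises 16 to the oxocarbenium ion, which F1 traps (Lewis-acid coupling of acetal-type electrophiles with alkenyltrifluoroborates, no transition metal, substrate control only). This should give 34 and its C2 epimer, the (2R,6S,7aR) isomer F2, in roughly equal amounts; they are separated by preparative HPLC and 34 goes on to step 22.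

Step 7 (one-pot Wittig, rearrangement and double hydrolysis; the β-alkoxy keto lactol 13 may eliminate or hydrolyse unevenly). Fallback through the lactone oxidation level, from 7 back to 16: 7 is methoxymethylenated with 9 as before but worked up neutral, and a trace of pyridinium p-toluenesulfonate in CH2Cl2 gives the methoxy acetal 12, which is isolated. CrO3/aq. H2SO4 in acetone at 0 °C hydrolyses both acetals and oxidises the lactol as it forms, giving (7aR)-4,4,7a-trimethyl-7,7a-dihydro-1-benzofuran-2,6(4H,5H)-dione (dehydrololiolide) F3. Li[(s-Bu)3BH] at −78 °C reduces the ketone to (6S,7aR)-6-hydroxy-4,4,7a-trimethyl-5,6,7,7a-tetrahydro-1-benzofuran-2(4H)-one (loliolide) F4. TBSCl/imidazole gives loliolide tert-butyldimethylsilyl ether F5, i-Bu2AlH in CH2Cl2 at −78 °C gives (6S,7aR)-6-[(tert-butyldimethylsilyl)oxy]-4,4,7a-trimethyl-2,4,5,6,7,7a-hexahydro-1-benzofuran-2-ol F6, and Boc2O/DMAP converts this into 16.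

Step 22 (slow-release Suzuki coupling of a hindered trisubstituted alkenylboron with a light-sensitive pentaenyl iodide). Fallback by reversed polarity and Stille coupling, from 34 back to 36: aqueous NaOH in THF frees the boronic acid 35, and N-iodosuccinimide in MeCN at 0 °C in the dark replaces boron by iodine with retention, giving tert-butyl{[(2S,6S,7aR)-2-[(1Z)-1-iodoprop-1-en-2-yl]-4,4,7a-trimethyl-2,4,5,6,7,7a-hexahydro-1-benzofuran-6-yl]oxy}dimethylsilane F7. On the polyene side, 29 is oxidised with MnO2 to (2E,4E)-3-methyl-5-(tributylstannyl)penta-2,4-dienal F8, and Horner–Wadsworth–Emmons reaction with 27 (NaN(SiMe3)2, THF, −78 °C) gives tert-butyl{[(2E,4E,6E,8E,10E)-4,9-dimethyl-11-(tributylstannyl)undeca-2,4,6,8,10-pentaen-1-yl]oxy}dimethylsilane F9. Stille coupling of F7 with F9 (Pd2(dba)3, AsPh3, N-methylpyrrolidone, rt, dark) gives 36.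

**Further compounds**
F1 | step 21 | potassium trifluoro[(1E)-1-(6-methyl-4,8-dioxo-1,3,6,2-dioxazaborocan-2-yl)prop-1-en-2-yl]borate | [K+].C/C(=C/B1OC(=O)CN(C)CC(=O)O1)[B-](F)(F)F
F2 | step 21 | 2-[(1Z)-2-[(2R,6S,7aR)-6-[(tert-butyldimethylsilyl)oxy]-4,4,7a-trimethyl-2,4,5,6,7,7a-hexahydro-1-benzofuran-2-yl]prop-1-en-1-yl]-6-methyl-1,3,6,2-dioxazaborocane-4,8-dione | C/C(=C/B3OC(=O)CN(C)CC(=O)O3)[C@H]1C=C2C(C)(C)C[C@H](O[Si](C)(C)C(C)(C)C)C[C@@]2(C)O1
F3 | step 7 | (7aR)-4,4,7a-trimethyl-7,7a-dihydro-1-benzofuran-2,6(4H,5H)-dione (dehydrololiolide) | O=C1C=C2C(C)(C)CC(=O)C[C@@]2(C)O1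
F4 | step 7 | (6S,7aR)-6-hydroxy-4,4,7a-trimethyl-5,6,7,7a-tetrahydro-1-benzofuran-2(4H)-one (loliolide) | O=C1C=C2C(C)(C)C[C@H](O)C[C@@]2(C)O1
F5 | step 7 | (6S,7aR)-6-[(tert-butyldimethylsilyl)oxy]-4,4,7a-trimethyl-5,6,7,7a-tetrahydro-1-benzofuran-2(4H)-one | O=C1C=C2C(C)(C)C[C@H](O[Si](C)(C)C(C)(C)C)C[C@@]2(C)O1
F6 | step 7 | (6S,7aR)-6-[(tert-butyldimethylsilyl)oxy]-4,4,7a-trimethyl-2,4,5,6,7,7a-hexahydro-1-benzofuran-2-ol | OC1C=C2C(C)(C)C[C@H](O[Si](C)(C)C(C)(C)C)C[C@@]2(C)O1
F7 | step 22 | tert-butyl{[(2S,6S,7aR)-2-[(1Z)-1-iodoprop-1-en-2-yl]-4,4,7a-trimethyl-2,4,5,6,7,7a-hexahydro-1-benzofuran-6-yl]oxy}dimethylsilane | C/C(=C/I)[C@@H]1C=C2C(C)(C)C[C@H](O[Si](C)(C)C(C)(C)C)C[C@@]2(C)O1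
F8 | step 22 | (2E,4E)-3-methyl-5-(tributylstannyl)penta-2,4-dienal | CCCC[Sn](CCCC)(CCCC)/C=C/C(C)=C/C=O
F9 | step 22 | tert-butyl{[(2E,4E,6E,8E,10E)-4,9-dimethyl-11-(tributylstannyl)undeca-2,4,6,8,10-pentaen-1-yl]oxy}dimethylsilane | CCCC[Sn](CCCC)(CCCC)/C=C/C(C)=C/C=C/C=C(C)/C=C/CO[Si](C)(C)C(C)(C)C
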